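**Strategy**

The route rests on disconnecting the dihydrofuran ring (O1, C2, C3, C3a, C7a) at the C2–C3 bond. C2–H is benzylic to the syringyl ring and α to O1, while C3 sits on the guaiacyl arene next to an ester-level carbon, so an ortho-(syringylmethoxy) aryldiazoacetate, built from 5-iodovanillin and syringaldehyde, should close by enantioselective rhodium-carbenoid 1,5-C–H insertion. This single operation forms the ring, sets C2 under catalyst control and, after in situ epimerisation at C3, delivers the trans arrangement. The precursor is an open-chain benzyl aryl ether. Both primary alcohols are then released in one reduction and acylated together with protected 4-hydroxybenzoic acid.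

Key step: step 6

Remark on numbering: ring atoms are numbered as in 2,3-dihydro-1-benzofuran; the target is (2S,3R), i.e. trans.

Remark on the catalyst: the sense of induction of the (R)-configured PTTL catalyst (delivery of the 2S series) is assumed by analogy with simpler ortho-benzyloxy aryldiazoacetates. The enantiomeric catalyst would be used if the first run shows the opposite sense.

**Route**

Step 1
Reactants: 1 syringaldehyde (4-hydroxy-3,5-dimethoxybenzaldehyde)
Product: 2 4-(tert-butyldimethylsilyloxy)-3,5-dimethoxybenzaldehyde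
Conditions: TBSCl (1.2 equiv), imidazole (2.5 equiv), DMF, rt
Reagents that add atoms: tert-butyldimethylsilyl chloride, CC(C)(C)[Si](C)(C)Cl
Why: Imidazole-mediated silylation of the acidic phenol should proceed despite the two flanking methoxy groups, and the aldehyde is inert.

Step 2
Reactants: 2 4-(tert-butyldimethylsilyloxy)-3,5-dimethoxybenzaldehyde
Product: 3 [4-(tert-butyldimethylsilyloxy)-3,5-dimethoxyphenyl]methanol
Conditions: NaBH4, MeOH–THF (1:1), 0 °C
Reagents that add atoms: none
Why: Borohydride reduction of the aldehyde is chemoselective, and the hindered aryl silyl ether should survive the short exposure at 0 °C.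

Step 3
Reactants: 3 [4-(tert-butyldimethylsilyloxy)-3,5-dimethoxyphenyl]methanol; 4 5-iodovanillin (4-hydroxy-3-iodo-5-methoxybenzaldehyde)
Product: 5 4-{[4-(tert-butyldimethylsilyloxy)-3,5-dimethoxybenzyl]oxy}-3-iodo-5-methoxybenzaldehyde
Conditions: PPh3, DIAD, THF, 0 °C → rt
Reagents that add atoms: none
Why: Mitsunobu etherification should work because the formyl- and iodo-substituted phenol is an acidic pronucleophile and the primary benzylic oxyphosphonium ion is readily displaced.

Step 4
Reactants: 5 4-{[4-(tert-butyldimethylsilyloxy)-3,5-dimethoxybenzyl]oxy}-3-iodo-5-methoxybenzaldehyde; 6 ethyl (triphenylphosphoranylidene)acetate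
Product: 7 ethyl (E)-3-(4-{[4-(tert-butyldimethylsilyloxy)-3,5-dimethoxybenzyl]oxy}-3-iodo-5-methoxyphenyl)prop-2-enoate
Conditions: toluene, 80 °C
Reagents that add atoms: none
Why: Wittig olefination with a stabilised ylide should give the (E)-cinnamate under thermodynamic control and leaves the aryl iodide and silyl ether untouched.

Step 5
Reactants: 7 ethyl (E)-3-(4-{[4-(tert-butyldimethylsilyloxy)-3,5-dimethoxybenzyl]oxy}-3-iodo-5-methoxyphenyl)prop-2-enoate; 8 ethyl diazoacetate
Product: 9 ethyl (E)-3-[4-{[4-(tert-butyldimethylsilyloxy)-3,5-dimethoxybenzyl]oxy}-3-(1-diazo-2-ethoxy-2-oxoethyl)-5-methoxyphenyl]prop-2-enoate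
Conditions: Pd(PPh3)4 (5 mol %), Ag2CO3 (0.5 equiv), Et3N (1.3 equiv, proton shuttle), toluene, rt
Reagents that add atoms: none
Why: Palladium-catalysed cross-coupling of an aryl iodide with the C–H bond of an acceptor diazo ester (oxidative addition, deprotonative palladation, reductive elimination) should retain the diazo group at room temperature.

Step 6
Reactants: 9 ethyl (E)-3-[4-{[4-(tert-butyldimethylsilyloxy)-3,5-dimethoxybenzyl]oxy}-3-(1-diazo-2-ethoxy-2-oxoethyl)-5-methoxyphenyl]prop-2-enoate
Product: 11 ethyl (2S,3S)-2-[4-(tert-butyldimethylsilyloxy)-3,5-dimethoxyphenyl]-5-[(E)-3-ethoxy-3-oxoprop-1-enyl]-7-methoxy-2,3-dihydro-1-benzofuran-3-carboxylate (trans diester), via cis-(2S,3R) diester 10 (not isolated)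
Conditions: Rh2(R-PTTL)4 (2 mol %), toluene, high dilution, −60 → −20 °C; then DBU (1.5 equiv), rt
Reagents that add atoms: none
Why: Rh(II) expels N2 from 9 to give a donor/acceptor rhodium carbenoid at the future C3, which inserts into one of the two enantiotopic C–H bonds of the OCH2 group (the future C2) through a concerted, asynchronous, hydride-transfer-like three-centre transition state; the closest known reaction type is the enantioselective intramolecular 1,5-C–H insertion of aryldiazoacetates into ortho-benzyloxy groups under chiral dirhodium carboxylate catalysis. The dihydrofuran ring is closed by C2–C3 bond formation through a five-membered insertion transition state (1,5-insertion), O1, C7a and C3a being already in place. C2 is set by the catalyst, whose phthalimido-walled chiral pocket selects one benzylic hydrogen, and C3 is first formed cis to the aryl group as the kinetic outcome of the compact insertion transition state. DBU then epimerises C3 alone through the ester enolate to the thermodynamically preferred trans (2S,3S) diester, while the non-acidic C2 is retained. The step needs 1,5-insertion to outrun carbene dimerisation and intermolecular attack on the cinnamate; this should be secured by the proximity and hydridic character of the benzylic C–H (activated by O1 and the electron-rich silyloxy-dimethoxyphenyl ring), by the low reactivity of an electron-poor alkene towards an electrophilic carbenoid, and by high dilution at low temperature.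

Step 7
Reactants: 11 ethyl (2S,3S)-2-[4-(tert-butyldimethylsilyloxy)-3,5-dimethoxyphenyl]-5-[(E)-3-ethoxy-3-oxoprop-1-enyl]-7-methoxy-2,3-dihydro-1-benzofuran-3-carboxylate
Product: 12 [(2S,3R)-2-[4-(tert-butyldimethylsilyloxy)-3,5-dimethoxyphenyl]-5-[(E)-3-hydroxyprop-1-enyl]-7-methoxy-2,3-dihydro-1-benzofuran-3-yl]methanol (trans diol)
Conditions: DIBAL-H (6 equiv), CH2Cl2, −78 → 0 °C; aq. Rochelle salt
Reagents that add atoms: none
Why: DIBAL-H should reduce both esters to primary alcohols (1,2-reduction of the cinnamate) without touching the aryl silyl ether or either stereocentre; the change of the C3 descriptor from S to R is only a change of CIP priorities.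

Step 8
Reactants: 13 4-hydroxybenzoic acid
Product: 15 4-(tert-butyldimethylsilyloxy)benzoic acid, via bis-silylated silyl ester 14 (not isolated)
Conditions: TBSCl (2.3 equiv), imidazole (5 equiv), DMF, rt; then AcOH–THF–H2O (3:1:1), rt
Reagents that add atoms: tert-butyldimethylsilyl chloride, CC(C)(C)[Si](C)(C)Cl
Why: Exhaustive silylation followed by mild aqueous acid should cleave only the labile silyl ester and leave the aryl silyl ether.

Step 9
Reactants: 12 [(2S,3R)-2-[4-(tert-butyldimethylsilyloxy)-3,5-dimethoxyphenyl]-5-[(E)-3-hydroxyprop-1-enyl]-7-methoxy-2,3-dihydro-1-benzofuran-3-yl]methanol; 15 4-(tert-butyldimethylsilyloxy)benzoic acid (2.4 equiv)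
Product: 16 [(2S,3R)-2-[4-(tert-butyldimethylsilyloxy)-3,5-dimethoxyphenyl]-5-[(E)-3-{[4-(tert-butyldimethylsilyloxy)benzoyl]oxy}prop-1-enyl]-7-methoxy-2,3-dihydro-1-benzofuran-3-yl]methyl 4-(tert-butyldimethylsilyloxy)benzoate
Conditions: DCC (2.4 equiv), DMAP (0.2 equiv), CH2Cl2, 0 °C → rt
Reagents that add atoms: none
Why: Steglich esterification should acylate both primary alcohols in one operation under neutral conditions that affect neither the allylic system nor the stereocentres.

Step 10
Reactants: 16 [(2S,3R)-2-[4-(tert-butyldimethylsilyloxy)-3,5-dimethoxyphenyl]-5-[(E)-3-{[4-(tert-butyldimethylsilyloxy)benzoyl]oxy}prop-1-enyl]-7-methoxy-2,3-dihydro-1-benzofuran-3-yl]methyl 4-(tert-butyldimethylsilyloxy)benzoate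
Product: 17 quiquesetinerviusin B
Conditions: TBAF (3.3 equiv), AcOH (3.6 equiv), THF, 0 °C
Reagents that add atoms: none
Why: Fluoride-mediated cleavage of the three aryl silyl ethers, buffered with acetic acid, should leave both benzoate esters, the cinnamyl system and the benzylic C2–O bond intact.

**Compound list**

1 | syringaldehyde (4-hydroxy-3,5-dimethoxybenzaldehyde) | COc1cc(C=O)cc(OC)c1O | starting material
2 | 4-(tert-butyldimethylsilyloxy)-3,5-dimethoxybenzaldehyde | COc1cc(C=O)cc(OC)c1O[Si](C)(C)C(C)(C)C | intermediate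
3 | [4-(tert-butyldimethylsilyloxy)-3,5-dimethoxyphenyl]methanol | COc1cc(CO)cc(OC)c1O[Si](C)(C)C(C)(C)C | intermediate
4 | 5-iodovanillin (4-hydroxy-3-iodo-5-methoxybenzaldehyde) | COc1cc(C=O)cc(I)c1O | starting material
5 | 4-{[4-(tert-butyldimethylsilyloxy)-3,5-dimethoxybenzyl]oxy}-3-iodo-5-methoxybenzaldehyde | COc1cc(C=O)cc(I)c1OCc1cc(OC)c(O[Si](C)(C)C(C)(C)C)c(OC)c1 | intermediate
6 | ethyl (triphenylphosphoranylidene)acetate | CCOC(=O)C=P(c1ccccc1)(c1ccccc1)c1ccccc1 | starting material
7 | ethyl (E)-3-(4-{[4-(tert-butyldimethylsilyloxy)-3,5-dimethoxybenzyl]oxy}-3-iodo-5-methoxyphenyl)prop-2-enoate | CCOC(=O)/C=C/c1cc(OC)c(OCc2cc(OC)c(O[Si](C)(C)C(C)(C)C)c(OC)c2)c(I)c1 | intermediate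
8 | ethyl diazoacetate | CCOC(=O)C=[N+]=[N-] | starting material
9 | ethyl (E)-3-[4-{[4-(tert-butyldimethylsilyloxy)-3,5-dimethoxybenzyl]oxy}-3-(1-diazo-2-ethoxy-2-oxoethyl)-5-methoxyphenyl]prop-2-enoate | CCOC(=O)/C=C/c1cc(OC)c(OCc2cc(OC)c(O[Si](C)(C)C(C)(C)C)c(OC)c2)c(C(=[N+]=[N-])C(=O)OCC)c1 | intermediate
10 | ethyl (2S,3R)-2-[4-(tert-butyldimethylsilyloxy)-3,5-dimethoxyphenyl]-5-[(E)-3-ethoxy-3-oxoprop-1-enyl]-7-methoxy-2,3-dihydro-1-benzofuran-3-carboxylate (cis diester) | COc1cc([C@H]2Oc3c(OC)cc(/C=C/C(=O)OCC)cc3[C@H]2C(=O)OCC)cc(OC)c1O[Si](C)(C)C(C)(C)C | intermediate (not isolated)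
11 | ethyl (2S,3S)-2-[4-(tert-butyldimethylsilyloxy)-3,5-dimethoxyphenyl]-5-[(E)-3-ethoxy-3-oxoprop-1-enyl]-7-methoxy-2,3-dihydro-1-benzofuran-3-carboxylate (trans diester) | COc1cc([C@H]2Oc3c(OC)cc(/C=C/C(=O)OCC)cc3[C@@H]2C(=O)OCC)cc(OC)c1O[Si](C)(C)C(C)(C)C | intermediate
12 | [(2S,3R)-2-[4-(tert-butyldimethylsilyloxy)-3,5-dimethoxyphenyl]-5-[(E)-3-hydroxyprop-1-enyl]-7-methoxy-2,3-dihydro-1-benzofuran-3-yl]methanol | COc1cc([C@H]2Oc3c(OC)cc(/C=C/CO)cc3[C@@H]2CO)cc(OC)c1O[Si](C)(C)C(C)(C)C | intermediate
13 | 4-hydroxybenzoic acid | O=C(O)c1ccc(O)cc1 | starting material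
14 | tert-butyldimethylsilyl 4-(tert-butyldimethylsilyloxy)benzoate | CC(C)(C)[Si](C)(C)Oc1ccc(cc1)C(=O)O[Si](C)(C)C(C)(C)C | intermediate (not isolated)
15 | 4-(tert-butyldimethylsilyloxy)benzoic acid | CC(C)(C)[Si](C)(C)Oc1ccc(cc1)C(=O)O | intermediate
16 | [(2S,3R)-2-[4-(tert-butyldimethylsilyloxy)-3,5-dimethoxyphenyl]-5-[(E)-3-{[4-(tert-butyldimethylsilyloxy)benzoyl]oxy}prop-1-enyl]-7-methoxy-2,3-dihydro-1-benzofuran-3-yl]methyl 4-(tert-butyldimethylsilyloxy)benzoate | COc1cc([C@H]2Oc3c(OC)cc(/C=C/COC(=O)c4ccc(O[Si](C)(C)C(C)(C)C)cc4)cc3[C@@H]2COC(=O)c2ccc(O[Si](C)(C)C(C)(C)C)cc2)cc(OC)c1O[Si](C)(C)C(C)(C)C | intermediate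
17 | quiquesetinerviusin B, [(2S,3R)-2-(4-hydroxy-3,5-dimethoxyphenyl)-5-[(E)-3-(4-hydroxybenzoyloxy)prop-1-enyl]-7-methoxy-2,3-dihydro-1-benzofuran-3-yl]methyl 4-hydroxybenzoate | COc1cc([C@H]2Oc3c(OC)cc(/C=C/COC(=O)c4ccc(O)cc4)cc3[C@@H]2COC(=O)c2ccc(O)cc2)cc(OC)c1O | target

**Step count and risks**

Total step count: 10. Longest linear sequence: 9 steps (steps 1–7, 9 and 10, from syringaldehyde); step 8 is a one-step side branch.

Steps most likely to fail:

Step 6 (key step). The discrimination of the two enantiotopic benzylic hydrogens may be eroded by the early, hydride-transfer-like transition state of this very electron-rich benzyl ether, so that the enantiomeric purity of the ring would be insufficient. The fallback replaces asymmetric catalysis by resolution. Setting out from 9, the insertion would be run with an achiral catalyst, Rh2(esp)2 in CH2Cl2 at room temperature, followed by the same DBU equilibration. This should give the trans diester as a racemate, that is 11 together with its enantiomer, the (2R,3R) trans diester F2. It forms by way of the cis diester 10 and its enantiomer, the (2R,3S) cis diester F1, neither of which is isolated. Preparative chromatography on a chiral stationary phase (SFC) would then separate 11 from F2, and the route is rejoined at 11.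

Step 5. Oxidative addition of palladium(0) into the hindered, electron-rich ortho-alkoxy aryl iodide may be slower than palladium-induced decomposition of the diazo ester, so that the diazo partner is consumed by carbene dimerisation. The fallback builds the carbon framework first and introduces the diazo group afterwards. Setting out from 7, a Negishi-type coupling with the Reformatsky reagent (2-ethoxy-2-oxoethyl)zinc bromide (Pd2(dba)3, XPhos, THF, rt to 50 °C) should give the arylacetate ethyl (E)-3-[4-{[4-(tert-butyldimethylsilyloxy)-3,5-dimethoxybenzyl]oxy}-3-(2-ethoxy-2-oxoethyl)-5-methoxyphenyl]prop-2-enoate F3. Regitz diazo transfer with 4-acetamidobenzenesulfonyl azide and DBU in MeCN (0 °C to rt) would then return to 9.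

Step 3. The activated para-silyloxybenzyl oxyphosphonium ion may ionise and be captured by the hydrazide anion faster than the doubly ortho-substituted phenoxide attacks it, so that the ether does not form. The fallback separates activation from etherification. Setting out from 3, treatment with PBr3 (Et2O, 0 °C) should give the benzyl bromide [4-(bromomethyl)-2,6-dimethoxyphenoxy](tert-butyl)dimethylsilane F4. Williamson alkylation of 4 with F4 (K2CO3, acetone, 50 °C) would come back to the route at 5.

**Further compounds**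

F1 | step 6 | ethyl (2R,3S)-2-[4-(tert-butyldimethylsilyloxy)-3,5-dimethoxyphenyl]-5-[(E)-3-ethoxy-3-oxoprop-1-enyl]-7-methoxy-2,3-dihydro-1-benzofuran-3-carboxylate (cis, enantiomer of 10) | COc1cc([C@@H]2Oc3c(OC)cc(/C=C/C(=O)OCC)cc3[C@@H]2C(=O)OCC)cc(OC)c1O[Si](C)(C)C(C)(C)C
F2 | step 6 | ethyl (2R,3R)-2-[4-(tert-butyldimethylsilyloxy)-3,5-dimethoxyphenyl]-5-[(E)-3-ethoxy-3-oxoprop-1-enyl]-7-methoxy-2,3-dihydro-1-benzofuran-3-carboxylate (trans, enantiomer of 11) | COc1cc([C@@H]2Oc3c(OC)cc(/C=C/C(=O)OCC)cc3[C@H]2C(=O)OCC)cc(OC)c1O[Si](C)(C)C(C)(C)C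
F3 | step 5 | ethyl (E)-3-[4-{[4-(tert-butyldimethylsilyloxy)-3,5-dimethoxybenzyl]oxy}-3-(2-ethoxy-2-oxoethyl)-5-methoxyphenyl]prop-2-enoate | CCOC(=O)/C=C/c1cc(OC)c(OCc2cc(OC)c(O[Si](C)(C)C(C)(C)C)c(OC)c2)c(CC(=O)OCC)c1
F4 | step 3 | [4-(bromomethyl)-2,6-dimethoxyphenoxy](tert-butyl)dimethylsilane | COc1cc(CBr)cc(OC)c1O[Si](C)(C)C(C)(C)C
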